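**Retrosynthetic overview**

- Rings are lettered A to E from the 2,4,6-trihydroxyphenyl end. The target 28 comes from its tetradecamethyl ether 27 by global O-demethylation. Ether 27 comes from a copper-catalysed ether coupling between the B6 phenol of the A–B unit 18 and the ring C bromide of the C–D–E unit 26.
- The strategy rests on ring B. B1 (oxygen to ring A), B3, B4, B5 (hydroxyls) and B6 (oxygen to ring C) carry five contiguous oxygens, and only B2 is CH. B3–B6 with their four oxygens come from dimethyl squarate; B1–B2 come from a 1-aryloxyvinyl group.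
- Ring B is closed by forming B2–B3 in a thermal cyclobutenone ring expansion (13 to 16). This leaves the B6 oxygen silylated and the B3 hydroxyl free, so ring C can later be attached at B6 only.
- Precursor 13 is built from 2,4,6-trimethoxyphenol: trichloroethene, ethynyl ether, hydrostannation, tin–lithium exchange, addition to the squarate, silylation.
- Bromide 26 is built from 4-bromo-2,6-dimethoxyphenol and (3,4,5-trimethoxyphenyl)boronic acid by O-arylation, formylation at D6, Dakin oxidation and a second O-arylation. Rings A, C, D and E are bought as arenes; ring B is the only ring formed.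

Key step: step 6

Remark: the 1-metalated aryl vinyl ether is reached through the aryl ethynyl ether, because bromination–dehydrobromination of an aryl vinyl ether gives the 2-bromovinyl isomer and direct deprotonation would compete with lithiation of ring A between two methoxy groups; compounds 1, 2, 9, 19 and 20 are taken to be purchasable.

**Route**

Step 1
Reactants: 1 2,4,6-trimethoxyphenol; 2 trichloroethene
Product: 4 2-{[(E)-1,2-dichloroethenyl]oxy}-1,3,5-trimethoxybenzene, via dichloroethyne 3 (not isolated)
Conditions: K2CO3, DMF, 70 °C, N2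
Reagents that add atoms: none
Why: K2CO3 should dehydrochlorinate trichloroethene to dichloroethyne, to which the phenoxide adds anti to give the (E)-1,2-dichlorovinyl ether (base-mediated addition of a phenol to trichloroethene), so the crowded ring A oxygen is bonded to an unhindered sp carbon.

Step 2
Reactants: 4 2-{[(E)-1,2-dichloroethenyl]oxy}-1,3,5-trimethoxybenzene
Product: 7 2-(ethynyloxy)-1,3,5-trimethoxybenzene, via chloroethynyl ether 5 (not isolated), via lithium acetylide 6 (not isolated)
Conditions: n-BuLi (2.2 equiv), THF, −78 to −40 °C; then H2O, −78 °C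
Reagents that add atoms: none
Why: Vinyl deprotonation with loss of LiCl gives the chloroalkyne, chlorine–lithium exchange gives the lithium aryloxyacetylide and the quench protonates it (ynol ether synthesis from 1,2-dichlorovinyl ethers), while at this temperature n-BuLi should not metalate ring A.

Step 3
Reactants: 7 2-(ethynyloxy)-1,3,5-trimethoxybenzene
Product: 8 tributyl[1-(2,4,6-trimethoxyphenoxy)ethenyl]stannane
Conditions: Bu3SnH (slow addition), Pd(PPh3)4 (2 mol %), THF, 0 °C to rt; chromatography on Et3N-deactivated silica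
Reagents that add atoms: tributyltin hydride, CCCC[SnH](CCCC)CCCC
Why: Syn hydrostannation of 1-oxyalkynes under zerovalent palladium catalysis places tin on the oxygen-bearing carbon, so the 1-stannylvinyl ether is expected as the main regioisomer.

Step 4
Reactants: 8 tributyl[1-(2,4,6-trimethoxyphenoxy)ethenyl]stannane; 9 dimethyl squarate
Product: 12 racemic 4-hydroxy-2,3-dimethoxy-4-[1-(2,4,6-trimethoxyphenoxy)ethenyl]cyclobut-2-en-1-one, via vinyllithium 10 (not isolated), via lithium alkoxide 11 (not isolated)
Conditions: n-BuLi, THF, −78 °C; then 9, THF, −78 °C; aq. NH4Cl, −78 °C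
Reagents that add atoms: none
Why: Tin–lithium exchange gives the 1-aryloxyvinyllithium without touching the acidic ring A C–H bonds, and 1,2-addition to one carbonyl of the symmetrical squarate ester gives the carbinol, whose new stereocenter forms as a racemate and is erased in step 6.

Step 5
Reactants: 12 racemic 4-hydroxy-2,3-dimethoxy-4-[1-(2,4,6-trimethoxyphenoxy)ethenyl]cyclobut-2-en-1-one
Product: 13 racemic 4-(tert-butyldimethylsilyloxy)-2,3-dimethoxy-4-[1-(2,4,6-trimethoxyphenoxy)ethenyl]cyclobut-2-en-1-one
Conditions: TBSOTf, 2,6-lutidine, CH2Cl2, −78 to 0 °C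
Reagents that add atoms: tert-butyldimethylsilyl trifluoromethanesulfonate, CC(C)(C)[Si](C)(C)OS(=O)(=O)C(F)(F)F
Why: Silyl triflate with a hindered pyridine base silylates tertiary alcohols, and the buffered low-temperature conditions should suppress acid-induced rearrangement of the squarate adduct to a cyclobutenedione.

Step 6
Reactants: 13 racemic 4-(tert-butyldimethylsilyloxy)-2,3-dimethoxy-4-[1-(2,4,6-trimethoxyphenoxy)ethenyl]cyclobut-2-en-1-one
Product: 16 4-(tert-butyldimethylsilyloxy)-2,3-dimethoxy-5-(2,4,6-trimethoxyphenoxy)phenol, via dienylketene 14 (not isolated), via cyclohexadienone 15 (not isolated)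
Conditions: toluene (0.02 M, degassed), 110 °C, argon
Reagents that add atoms: none
Why: Heating should open the cyclobutenone by thermal four-electron conrotatory cleavage of the C1–C4 bond to dienylketene 14, which closes by six-electron disrotatory electrocyclization between the ketene carbon (future B3) and the vinyl CH2 terminus (future B2) to cyclohexadienone 15, and enolization then gives phenol 16. This is the Moore ring expansion of 4-alkenyl-4-oxycyclobutenones made from squarate esters, a known route to mono-protected hydroquinones. Ring B closes in the electrocyclic mode, the new B2–B3 bond being the only skeletal bond formed. No stereocenter is created; the carbinol stereocenter of racemic 13 becomes the sp2 carbon B6. The selectivity needed is torquoselectivity in the ring opening: the silyloxy donor on C4 rotates outward, which turns the aryloxyvinyl group inward next to the ketene, the (3Z) geometry required for closure. Because silicon stays on the former carbinol oxygen (B6) while the ketene oxygen emerges as the free B3 hydroxyl, the two para oxygens leave the step differentiated.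

Step 7
Reactants: 16 4-(tert-butyldimethylsilyloxy)-2,3-dimethoxy-5-(2,4,6-trimethoxyphenoxy)phenol
Product: 17 tert-butyldimethyl[2,3,4-trimethoxy-6-(2,4,6-trimethoxyphenoxy)phenoxy]silane
Conditions: MeI, K2CO3, acetone, rt
Reagents that add atoms: iodomethane, CI
Why: Williamson methylation of the only free phenol (B3–OH) under mild carbonate conditions should leave the aryl silyl ether at B6, which is shielded by two ortho substituents, intact.

Step 8
Reactants: 17 tert-butyldimethyl[2,3,4-trimethoxy-6-(2,4,6-trimethoxyphenoxy)phenoxy]silane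
Product: 18 2,3,4-trimethoxy-6-(2,4,6-trimethoxyphenoxy)phenol
Conditions: Bu4NF, AcOH, THF, 0 °C, argon
Reagents that add atoms: none
Why: Fluoride cleaves the aryl silyl ether, and the acetic acid buffer keeps the electron-rich B6 phenol protonated so that it is not oxidized by air.

Step 9
Reactants: 19 4-bromo-2,6-dimethoxyphenol; 20 (3,4,5-trimethoxyphenyl)boronic acid
Product: 21 5-bromo-1,3-dimethoxy-2-(3,4,5-trimethoxyphenoxy)benzene
Conditions: Cu(OAc)2 (2 equiv), pyridine, 4 Å molecular sieves, CH2Cl2, air, rt
Reagents that add atoms: none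
Why: Chan–Lam O-arylation mediated by divalent copper accepts phenols with two ortho substituents and leaves the aryl bromide untouched, giving the C4–O–D1 ether with the ring C bromide in place.

Step 10
Reactants: 21 5-bromo-1,3-dimethoxy-2-(3,4,5-trimethoxyphenoxy)benzene
Product: 23 6-(4-bromo-2,6-dimethoxyphenoxy)-2,3,4-trimethoxybenzaldehyde, via iminium chloride 22 (not isolated)
Conditions: POCl3, DMF, 0 to 60 °C; then aq. NaOAc
Reagents that add atoms: N,N-dimethylformamide, CN(C)C=O; water, O
Why: Vilsmeier–Haack formylation should go to D6 (equivalent to D2 by symmetry), which is ortho to an aryloxy and a methoxy group and para to a methoxy group, whereas ring C is deactivated by bromine, and the first formyl group stops a second substitution.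

Step 11
Reactants: 23 6-(4-bromo-2,6-dimethoxyphenoxy)-2,3,4-trimethoxybenzaldehyde
Product: 25 6-(4-bromo-2,6-dimethoxyphenoxy)-2,3,4-trimethoxyphenol, via aryl formate 24 (not isolated)
Conditions: 30% H2O2, H2SO4 (cat.), MeOH, rt
Reagents that add atoms: hydrogen peroxide, OO
Why: Acid-catalysed Dakin oxidation of an ortho- and para-alkoxylated benzaldehyde proceeds by aryl migration in the peroxide adduct, and the resulting formate is methanolysed in the same flask to the D6 phenol.

Step 12
Reactants: 25 6-(4-bromo-2,6-dimethoxyphenoxy)-2,3,4-trimethoxyphenol; 20 (3,4,5-trimethoxyphenyl)boronic acid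
Product: 26 5-bromo-1,3-dimethoxy-2-[3,4,5-trimethoxy-2-(3,4,5-trimethoxyphenoxy)phenoxy]benzene
Conditions: Cu(OAc)2 (2 equiv), pyridine, 4 Å molecular sieves, CH2Cl2, air, rt
Reagents that add atoms: none
Why: A second Chan–Lam O-arylation attaches ring E to the hindered D6 phenol under conditions that again spare the ring C bromide.

Step 13
Reactants: 18 2,3,4-trimethoxy-6-(2,4,6-trimethoxyphenoxy)phenol; 26 5-bromo-1,3-dimethoxy-2-[3,4,5-trimethoxy-2-(3,4,5-trimethoxyphenoxy)phenoxy]benzene
Product: 27 tetradecamethyl ether of the target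
Conditions: CuI (10 mol %), picolinic acid (20 mol %), K3PO4, DMSO, 100 °C, argon
Reagents that add atoms: none
Why: Ullmann-type diaryl ether synthesis with monovalent copper and picolinic acid is suited to phenols with two ortho substituents, and the bromide carbon C1 of ring C is flanked only by hydrogens.

Step 14
Reactants: 27 tetradecamethyl ether of the target
Product: 28 target pentamer CNP0273977.0
Conditions: BBr3 (3 equiv per OMe), CH2Cl2, −78 °C to rt; then H2O, 0 °C, argon
Reagents that add atoms: none
Why: BBr3 cleaves aryl methyl ethers by coordination to oxygen and bromide attack at the methyl carbon, the diaryl ether bonds offer no sp3 carbon and should survive, and hydrolysis of the aryl borates frees all fourteen hydroxyls under exclusion of air.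

**Compound list**

1 | 2,4,6-trimethoxyphenol | COc1cc(OC)c(O)c(OC)c1 | starting material
2 | trichloroethene | ClC=C(Cl)Cl | starting material
3 | dichloroethyne | ClC#CCl | intermediate
4 | 2-{[(E)-1,2-dichloroethenyl]oxy}-1,3,5-trimethoxybenzene | COc1cc(OC)c(O/C(Cl)=C\Cl)c(OC)c1 | intermediate
5 | 2-[(chloroethynyl)oxy]-1,3,5-trimethoxybenzene | COc1cc(OC)c(OC#CCl)c(OC)c1 | intermediate
6 | lithium 2-(2,4,6-trimethoxyphenoxy)ethynide | [Li]C#COc1c(OC)cc(OC)cc1OC | intermediate
7 | 2-(ethynyloxy)-1,3,5-trimethoxybenzene | COc1cc(OC)c(OC#C)c(OC)c1 | intermediate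
8 | tributyl[1-(2,4,6-trimethoxyphenoxy)ethenyl]stannane | CCCC[Sn](CCCC)(CCCC)C(=C)Oc1c(OC)cc(OC)cc1OC | intermediate
9 | dimethyl squarate (3,4-dimethoxycyclobut-3-ene-1,2-dione) | COC1=C(OC)C(=O)C1=O | starting material
10 | [1-(2,4,6-trimethoxyphenoxy)ethenyl]lithium | [Li]C(=C)Oc1c(OC)cc(OC)cc1OC | intermediate
11 | lithium alkoxide of carbinol 12 (racemic) | [Li]OC1(C(=C)Oc2c(OC)cc(OC)cc2OC)C(OC)=C(OC)C1=O | intermediate
12 | racemic 4-hydroxy-2,3-dimethoxy-4-[1-(2,4,6-trimethoxyphenoxy)ethenyl]cyclobut-2-en-1-one | COC1=C(OC)C(O)(C(=C)Oc2c(OC)cc(OC)cc2OC)C1=O | intermediate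
13 | racemic 4-(tert-butyldimethylsilyloxy)-2,3-dimethoxy-4-[1-(2,4,6-trimethoxyphenoxy)ethenyl]cyclobut-2-en-1-one | COC1=C(OC)C(O[Si](C)(C)C(C)(C)C)(C(=C)Oc2c(OC)cc(OC)cc2OC)C1=O | intermediate
14 | (3Z)-4-(tert-butyldimethylsilyloxy)-2,3-dimethoxy-5-(2,4,6-trimethoxyphenoxy)hexa-1,3,5-trien-1-one | O=C=C(OC)/C(OC)=C(/O[Si](C)(C)C(C)(C)C)C(=C)Oc1c(OC)cc(OC)cc1OC | intermediate
15 | 4-(tert-butyldimethylsilyloxy)-2,3-dimethoxy-5-(2,4,6-trimethoxyphenoxy)cyclohexa-2,4-dien-1-one | O=C1CC(Oc2c(OC)cc(OC)cc2OC)=C(O[Si](C)(C)C(C)(C)C)C(OC)=C1OC | intermediate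
16 | 4-(tert-butyldimethylsilyloxy)-2,3-dimethoxy-5-(2,4,6-trimethoxyphenoxy)phenol | COc1cc(OC)c(Oc2cc(O)c(OC)c(OC)c2O[Si](C)(C)C(C)(C)C)c(OC)c1 | intermediate
17 | tert-butyldimethyl[2,3,4-trimethoxy-6-(2,4,6-trimethoxyphenoxy)phenoxy]silane | COc1cc(OC)c(Oc2cc(OC)c(OC)c(OC)c2O[Si](C)(C)C(C)(C)C)c(OC)c1 | intermediate
18 | 2,3,4-trimethoxy-6-(2,4,6-trimethoxyphenoxy)phenol | COc1cc(OC)c(Oc2cc(OC)c(OC)c(OC)c2O)c(OC)c1 | intermediate
19 | 4-bromo-2,6-dimethoxyphenol | COc1cc(Br)cc(OC)c1O | starting material
20 | (3,4,5-trimethoxyphenyl)boronic acid | COc1cc(B(O)O)cc(OC)c1OC | starting material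
21 | 5-bromo-1,3-dimethoxy-2-(3,4,5-trimethoxyphenoxy)benzene | COc1cc(Br)cc(OC)c1Oc1cc(OC)c(OC)c(OC)c1 | intermediate
22 | {[6-(4-bromo-2,6-dimethoxyphenoxy)-2,3,4-trimethoxyphenyl]methylidene}dimethylazanium chloride | COc1cc(Br)cc(OC)c1Oc1cc(OC)c(OC)c(OC)c1C=[N+](C)C.[Cl-] | intermediate
23 | 6-(4-bromo-2,6-dimethoxyphenoxy)-2,3,4-trimethoxybenzaldehyde | COc1cc(Br)cc(OC)c1Oc1cc(OC)c(OC)c(OC)c1C=O | intermediate
24 | 6-(4-bromo-2,6-dimethoxyphenoxy)-2,3,4-trimethoxyphenyl formate | COc1cc(Br)cc(OC)c1Oc1cc(OC)c(OC)c(OC)c1OC=O | intermediate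
25 | 6-(4-bromo-2,6-dimethoxyphenoxy)-2,3,4-trimethoxyphenol | COc1cc(Br)cc(OC)c1Oc1cc(OC)c(OC)c(OC)c1O | intermediate
26 | 5-bromo-1,3-dimethoxy-2-[3,4,5-trimethoxy-2-(3,4,5-trimethoxyphenoxy)phenoxy]benzene | COc1cc(Br)cc(OC)c1Oc1cc(OC)c(OC)c(OC)c1Oc1cc(OC)c(OC)c(OC)c1 | intermediate
27 | tetradecamethyl ether of the target (all fourteen hydroxyls as OMe) | COc1cc(OC)c(Oc2cc(OC)c(OC)c(OC)c2Oc2cc(OC)c(Oc3cc(OC)c(OC)c(OC)c3Oc3cc(OC)c(OC)c(OC)c3)c(OC)c2)c(OC)c1 | intermediate
28 | CNP0273977.0 (pentameric phlorotannin, rings A–E) | Oc1cc(O)c(Oc2cc(O)c(O)c(O)c2Oc2cc(O)c(Oc3cc(O)c(O)c(O)c3Oc3cc(O)c(O)c(O)c3)c(O)c2)c(O)c1 | target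

**Step count**

Total: 14 steps. Longest linear sequence: 10 steps (steps 1–8, 13, 14). The C–D–E branch is 4 steps (9–12) before the convergent coupling.

**Steps most likely to fail**

Step 6. The opened dienylketene may be diverted before the six-electron closure, by loss of the silyl group, ketene dimerisation or capture by adventitious nucleophiles. The fallback reaches phenol 18 without a ring expansion and sets out from compound 1. Purchasable 5-bromo-1,2,3-trimethoxybenzene F2 would be formylated ortho to bromine under Rieche conditions (Cl2CHOMe, TiCl4, CH2Cl2, 0 °C) to 6-bromo-2,3,4-trimethoxybenzaldehyde F3. Ullmann coupling of F3 with phenol 1 (CuI, picolinic acid, K3PO4, DMSO, 90 °C), helped by the ortho formyl group, should give 2,3,4-trimethoxy-6-(2,4,6-trimethoxyphenoxy)benzaldehyde F4. Dakin oxidation of F4 (H2O2, cat. H2SO4, MeOH) then gives the B6 phenol, so the fallback comes back to the route at compound 18.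

Step 3. Tin may be delivered to the terminal carbon instead of the oxygen-bearing carbon, or the ynol ether may oligomerise at palladium faster than it is hydrostannated. The fallback sets out from compound 7. Markovnikov hydrobromination with HBr made in the flask (TMSBr, MeOH, CH2Cl2, −40 °C) goes through the oxygen-stabilised vinyl cation and should give 2-[(1-bromoethenyl)oxy]-1,3,5-trimethoxybenzene F1. Bromine–lithium exchange on F1 (t-BuLi, 2 equiv, Et2O, −78 °C) gives the vinyllithium, so the fallback comes back to the route at compound 10, which is added to 9 as in step 4.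

Step 13. Turnover at copper may be slow for the phenoxide with two ortho substituents and the electron-rich bromide, so that protodebromination of 26 and oxidation of the phenoxide take over. The fallback sets out from compound 26. Miyaura borylation (B2pin2, Pd(dppf)Cl2, KOAc, dioxane, 90 °C) should give 2-{3,5-dimethoxy-4-[3,4,5-trimethoxy-2-(3,4,5-trimethoxyphenoxy)phenoxy]phenyl}-4,4,5,5-tetramethyl-1,3,2-dioxaborolane F5. Oxidative removal of pinacol (NaIO4, NH4OAc, acetone–water) gives {3,5-dimethoxy-4-[3,4,5-trimethoxy-2-(3,4,5-trimethoxyphenoxy)phenoxy]phenyl}boronic acid F6. Chan–Lam coupling of F6 with phenol 18 (Cu(OAc)2, pyridine, 4 Å molecular sieves, CH2Cl2, air), the same reaction type as steps 9 and 12, comes back to the route at compound 27.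

**Further compounds**

F1 | step 3 | 2-[(1-bromoethenyl)oxy]-1,3,5-trimethoxybenzene | COc1cc(OC)c(OC(Br)=C)c(OC)c1
F2 | step 6 | 5-bromo-1,2,3-trimethoxybenzene | COc1cc(Br)cc(OC)c1OC
F3 | step 6 | 6-bromo-2,3,4-trimethoxybenzaldehyde | O=Cc1c(Br)cc(OC)c(OC)c1OC
F4 | step 6 | 2,3,4-trimethoxy-6-(2,4,6-trimethoxyphenoxy)benzaldehyde | COc1cc(OC)c(Oc2cc(OC)c(OC)c(OC)c2C=O)c(OC)c1
F5 | step 13 | 2-{3,5-dimethoxy-4-[3,4,5-trimethoxy-2-(3,4,5-trimethoxyphenoxy)phenoxy]phenyl}-4,4,5,5-tetramethyl-1,3,2-dioxaborolane | COc1cc(B2OC(C)(C)C(C)(C)O2)cc(OC)c1Oc1cc(OC)c(OC)c(OC)c1Oc1cc(OC)c(OC)c(OC)c1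
F6 | step 13 | {3,5-dimethoxy-4-[3,4,5-trimethoxy-2-(3,4,5-trimethoxyphenoxy)phenoxy]phenyl}boronic acid | COc1cc(B(O)O)cc(OC)c1Oc1cc(OC)c(OC)c(OC)c1Oc1cc(OC)c(OC)c(OC)c1
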